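The earlier runs and the new flask are simulated from invented constants, noise included.

A closed flask that spends nucleophile in a steady ratio to the electrophile reacted has one invariant: nucleophile minus that ratio times electrophile.

| flask | electrophile | nucleophile | remark | time |
|---|---|---|---|---|
| winter | 0.30 M | 0.60 equiv | run made earlier |  |
| summer | 0.30 M | 2.4 equiv | run made earlier |  |
| spring | 0.60 M | 1.2 equiv | run made earlier |  |
| flask | 0.30 M | 1.20 equiv |  | 6.0 min |

- winter (time / min: electrophile / %, product / %): 0.667: 67, 34; 1.33: 53, 44; 2.00: 48, 53; 3.00: 43, 54; 4.00: 44, 52
- summer (time / min: electrophile / %, product / %): 0.250: 38, 61; 0.500: 22, 80; 1.00: 12, 92; 2.00: 0, 96; 4.00: 0, 100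
- spring (time / min: electrophile / %, product / %): 0.667: 38, 64; 1.33: 20, 79; 2.00: 11, 86; 3.00: 7, 93; 4.00: 3, 91

(readings scatter by 2 percentage points)

- the earlier runs do not show how much of nucleophile is bound; that part of a forecast is a guess

* part of the electrophile that has reacted at 6.0 min
* share of the unused nucleophile that is free and not bound as protonated nucleophile, at 6.0 min

The winter run levels off with electrophile readings of 43 % and 44 %, while the summer run, with more nucleophile, reads 0 %. So the winter run reads as short of nucleophile, the limiting reagent there. Its last two readings give:

cost = 0.60 equiv / 56.5 % = 1.06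

This cost is the nucleophile spent per electrophile reacted, a reading with the scatter of the runs.

The new flask holds twice the winter charge of nucleophile. Its reach, the part of the electrophile its nucleophile can pay for, looks impossible:

reach = 1.20 equiv / 1.06 = 113 %

A part above the whole charge is no conversion. The figure says that the reach of the new flask lies above complete reaction, so electrophile reads as the limiting reagent there. This reckoning puts no value on the conversion at 6.0 min.

The forecast gives 97 % reacted (93 % to 99 %) and 75 % of the unused nucleophile free (35 % to 97 %), reading “roughly one nucleophile consumed per product”.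

The flask gives 93.5 % reacted and 73.2 % free.

    crystals ⇌ acid set free, rate k1*(cs1 - [acid set free]) while solid is left; crystals form when [acid set free] > cs1 (solubility = 5.60 mM, k = 0.212 s⁻¹)
    acid set free → by-product carried off (k = 9.11 × 10⁻⁴ s⁻¹)
    2 nucleophile → homo dimer (k = 0.0160 L mol⁻¹ s⁻¹)
    electrophile + nucleophile → acid set free + product (k = 0.148 L mol⁻¹ s⁻¹)
    nucleophile + acid set free ⇌ protonated nucleophile, settled at all times (K = 61.0 L mol⁻¹)

The flask stands below its reach, with 6.5 % of its electrophile unreacted and 6.0 % of its nucleophile still free. A neighbour flask charged with 0.480 equiv of nucleophile lies under the cost, so its reach is 45.3 %. That neighbour gives 45.9 % reacted at 6.0 min, with 0.088 % of its nucleophile still free.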